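**Retrosynthetic overview**
- Endgame under acid only: the carbocycle is closed last through the C4–C4a bond (Friedel–Crafts attack of the oxygenated benzene ring on a formyl carbon attached to C3, then dehydration to C3=C4), with both tert-butyl esters and the benzyl ether removed in the same pot.
- C4 is brought in by formylation of the succinate CH2 next to the methyl ester.
- Key disconnection C1–C2: the carbene-generated homoenolate of a 4-oxobut-2-enoate (its normally electrophilic β-carbon used as a nucleophile) adds to the exocyclic carbon of a p-quinone methide; both stereocentres are set here and methanol releases the methyl ester.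
- The quinone methide comes from a sulfone made from a pyranone-4-carbaldehyde, 2-(benzyloxy)phenol and a sulfinic acid.
- Ring order: pyranone ring first (oxalate Claisen/lactonisation, then SeO2), benzene ring bought, carbocycle last.

Assumption: every starting material named below is taken as a catalogue compound, and the enantiomer of the triazolium catalyst is chosen to match the target.

**Step 1**
Reactants: 1 methyl 3-methylbut-2-enoate; 2 di-tert-butyl oxalate
Product: 4 tert-butyl 4-methyl-2-oxo-2H-pyran-6-carboxylate, via open-chain enol diester 3 (not isolated)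
Conditions: KOt-Bu (1.1 equiv), THF, 0 °C to rt; then AcOH, toluene, 80 °C
Reagents that add atoms: none
Why: γ-selective crossed Claisen condensation of the potassium dienolate of 1 with the non-enolisable oxalate, then lactonisation of the (2Z,4Z)-enol 3 with loss of methanol (the classical oxalate route to 2-pyranone-6-carboxylates); no stereocentre is formed.

**Step 2**
Reactants: 4 tert-butyl 4-methyl-2-oxo-2H-pyran-6-carboxylate
Product: 5 tert-butyl 4-formyl-2-oxo-2H-pyran-6-carboxylate
Conditions: SeO2 (1.3 equiv), 1,4-dioxane, 100 °C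
Reagents that add atoms: selenium dioxide, O=[Se]=O
Why: Riley oxidation of the vinylogously activated 4-methyl group, as for 4-methylcoumarins; the ester and ring are untouched and no stereocentre is formed.

**Step 3**
Reactants: 5 tert-butyl 4-formyl-2-oxo-2H-pyran-6-carboxylate; 6 2-(benzyloxy)phenol
Product: 8 tert-butyl 4-{[3-(benzyloxy)-4-hydroxyphenyl](4-methylbenzenesulfonyl)methyl}-2-oxo-2H-pyran-6-carboxylate (racemic), via carbinol 7 (not isolated)
Conditions: TolSO2H (1.5 equiv), (CF3)2CHOH/CH2Cl2, rt
Reagents that add atoms: p-toluenesulfinic acid, Cc1ccc(cc1)S(=O)O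
Why: Friedel–Crafts hydroxyalkylation of the phenol para to its free OH by the electron-poor aldehyde gives carbinol 7, which ionises through its p-hydroxybenzylic cation and is trapped by the sulfinic acid (the usual three-component synthesis of sulfone precursors of quinone methides); the new centre is racemic and is erased in step 4.

**Step 4**
Reactants: 8 tert-butyl 4-{[3-(benzyloxy)-4-hydroxyphenyl](4-methylbenzenesulfonyl)methyl}-2-oxo-2H-pyran-6-carboxylate; 9 tert-butyl (2E)-4-oxobut-2-enoate
Product: 11 1-tert-butyl 4-methyl (2R)-2-{(S)-[3-(benzyloxy)-4-hydroxyphenyl][6-(tert-butoxycarbonyl)-2-oxo-2H-pyran-4-yl]methyl}butanedioate, via p-quinone methide 10 (not isolated)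
Conditions: 9 (2 equiv), chiral aminoindanol-derived N-mesityl triazolium tetrafluoroborate (10 mol %), i-Pr2NEt (1.5 equiv), MeOH (5 equiv), THF, 0 °C to rt
Reagents that add atoms: methanol, CO
Why: Proposed new method: the carbene adds to aldehyde 9 to give a Breslow intermediate whose β-carbon (normally the electrophilic enal terminus, here C2) is nucleophilic and attacks the exocyclic carbon (C1) of quinone methide 10, which base releases slowly from sulfone 8, with rearomatisation as driving force; tautomerisation to the acyl azolium and methanolysis give the methyl ester and free the catalyst, and the chiral triazolium controls the face of the homoenolate and its approach to the quinone methide, so C1 and C2 are both set in this one C–C bond formation; the closest known reaction types are carbene-catalysed homoenolate additions of enals and 4-oxoenoates to chalcones with methanol turnover, carbene-catalysed 1,6-additions to p-quinone methides, and base-triggered quinone methide generation from sulfones.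

**Step 5**
Reactants: 11 1-tert-butyl 4-methyl (2R)-2-{(S)-[3-(benzyloxy)-4-hydroxyphenyl][6-(tert-butoxycarbonyl)-2-oxo-2H-pyran-4-yl]methyl}butanedioate
Product: 12 1-tert-butyl 4-methyl (2S,3Z)-2-{(S)-[3-(benzyloxy)-4-hydroxyphenyl][6-(tert-butoxycarbonyl)-2-oxo-2H-pyran-4-yl]methyl}-3-(hydroxymethylidene)butanedioate
Conditions: LiN(i-Pr)2 (2.1 equiv), THF, −78 °C; HCO2CH2CF3 (2.5 equiv), −78 to −40 °C; AcOH quench
Reagents that add atoms: 2,2,2-trifluoroethyl formate, O=COCC(F)(F)F
Why: crossed Claisen formylation of the kinetic lithium enolate of the methyl ester CH2, the only unhindered enolisable site (C2–H is tertiary beside the bulky tert-butyl ester and C1–H is shielded and deactivated by the para-phenoxide formed first), so C1 and C2 stay intact; the descriptor at C2 changes only because the priorities change, and the product rests as the hydrogen-bonded Z-enol.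

**Step 6**
Reactants: 12 1-tert-butyl 4-methyl (2S,3Z)-2-{(S)-[3-(benzyloxy)-4-hydroxyphenyl][6-(tert-butoxycarbonyl)-2-oxo-2H-pyran-4-yl]methyl}-3-(hydroxymethylidene)butanedioate
Product: 14 (1R,2S)-1-(6-carboxy-2-oxo-2H-pyran-4-yl)-6,7-dihydroxy-3-(methoxycarbonyl)-1,2-dihydronaphthalene-2-carboxylic acid, via cyclised protected diester 13 (not isolated)
Conditions: CF3CO2H/CH2Cl2 1:4, 0 °C; then C6HMe5 (5 equiv), CF3CO2H, rt
Reagents that add atoms: none
Why: acid-mediated cyclodehydration of the hydroxymethylene ester (intramolecular Friedel–Crafts hydroxyalkylation para to the benzyloxy oxygen, then loss of water to the conjugated C3=C4 bond, the classical aryldihydronaphthalene ring closure) followed by acidolysis of both tert-butyl esters and the benzyl ether with a cation scavenger; no base is present, so both stereocentres are carried through unchanged.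

**Compound list**
1 | methyl 3-methylbut-2-enoate | CC(C)=CC(=O)OC | starting material
2 | di-tert-butyl oxalate | CC(C)(C)OC(=O)C(=O)OC(C)(C)C | starting material
3 | 1-tert-butyl 6-methyl (2Z,4Z)-2-hydroxy-4-methylhexa-2,4-dienedioate | CC(C)(C)OC(=O)C(/O)=C/C(C)=C\C(=O)OC | intermediate (not isolated)
4 | tert-butyl 4-methyl-2-oxo-2H-pyran-6-carboxylate | Cc1cc(C(=O)OC(C)(C)C)oc(=O)c1 | intermediate
5 | tert-butyl 4-formyl-2-oxo-2H-pyran-6-carboxylate | O=Cc1cc(C(=O)OC(C)(C)C)oc(=O)c1 | intermediate
6 | 2-(benzyloxy)phenol | Oc1ccccc1OCc1ccccc1 | starting material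
7 | tert-butyl 4-{[3-(benzyloxy)-4-hydroxyphenyl](hydroxy)methyl}-2-oxo-2H-pyran-6-carboxylate (racemic) | OC(c1ccc(O)c(OCc2ccccc2)c1)c1cc(C(=O)OC(C)(C)C)oc(=O)c1 | intermediate (not isolated)
8 | tert-butyl 4-{[3-(benzyloxy)-4-hydroxyphenyl](4-methylbenzenesulfonyl)methyl}-2-oxo-2H-pyran-6-carboxylate (racemic) | Cc1ccc(cc1)S(=O)(=O)C(c1ccc(O)c(OCc2ccccc2)c1)c1cc(C(=O)OC(C)(C)C)oc(=O)c1 | intermediate
9 | tert-butyl (2E)-4-oxobut-2-enoate | CC(C)(C)OC(=O)/C=C/C=O | starting material
10 | tert-butyl 4-{[3-(benzyloxy)-4-oxocyclohexa-2,5-dien-1-ylidene]methyl}-2-oxo-2H-pyran-6-carboxylate (exocyclic alkene geometry not defined) | O=C1C=CC(=Cc2cc(C(=O)OC(C)(C)C)oc(=O)c2)C=C1OCc1ccccc1 | intermediate (not isolated)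
11 | 1-tert-butyl 4-methyl (2R)-2-{(S)-[3-(benzyloxy)-4-hydroxyphenyl][6-(tert-butoxycarbonyl)-2-oxo-2H-pyran-4-yl]methyl}butanedioate | Oc1ccc(cc1OCc1ccccc1)[C@@H](c1cc(C(=O)OC(C)(C)C)oc(=O)c1)[C@@H](CC(=O)OC)C(=O)OC(C)(C)C | intermediate
12 | 1-tert-butyl 4-methyl (2S,3Z)-2-{(S)-[3-(benzyloxy)-4-hydroxyphenyl][6-(tert-butoxycarbonyl)-2-oxo-2H-pyran-4-yl]methyl}-3-(hydroxymethylidene)butanedioate | Oc1ccc(cc1OCc1ccccc1)[C@@H](c1cc(C(=O)OC(C)(C)C)oc(=O)c1)[C@@H](/C(=C/O)C(=O)OC)C(=O)OC(C)(C)C | intermediate
13 | 2-tert-butyl 3-methyl (1R,2S)-7-(benzyloxy)-1-[6-(tert-butoxycarbonyl)-2-oxo-2H-pyran-4-yl]-6-hydroxy-1,2-dihydronaphthalene-2,3-dicarboxylate | COC(=O)C1=Cc2cc(O)c(OCc3ccccc3)cc2[C@@H](c2cc(C(=O)OC(C)(C)C)oc(=O)c2)[C@@H]1C(=O)OC(C)(C)C | intermediate (not isolated)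
14 | (1R,2S)-1-(6-carboxy-2-oxo-2H-pyran-4-yl)-6,7-dihydroxy-3-(methoxycarbonyl)-1,2-dihydronaphthalene-2-carboxylic acid | COC(=O)C1=Cc2cc(O)c(O)cc2[C@@H](c2cc(C(=O)O)oc(=O)c2)[C@@H]1C(=O)O | target

**Totals**
Total step count: 6. Longest linear sequence: 6 steps (1 → 4 → 5 → 8 → 11 → 12 → 14).

**Three steps most likely to fail**

Step 4 is the riskiest. The homoenolate may be protonated instead of adding, the Breslow intermediate may add through its acyl carbon, or the diastereo- and enantioselectivity on an unblocked, in situ quinone methide may be poor. The fallback sets out from 8. The same quinone methide 10 is released with i-Pr2NEt in the presence of methyl 4-oxobutanoate and a diarylprolinol silyl ether, so that an enamine (a precedented aldehyde 1,6-addition to p-quinone methides) forms the C1–C2 bond and gives methyl (3R,4S)-4-[3-(benzyloxy)-4-hydroxyphenyl]-4-[6-(tert-butoxycarbonyl)-2-oxo-2H-pyran-4-yl]-3-formylbutanoate F1. The aldehyde is oxidised with NaClO2/NaH2PO4/2-methylbut-2-ene to (2R)-2-{(S)-[3-(benzyloxy)-4-hydroxyphenyl][6-(tert-butoxycarbonyl)-2-oxo-2H-pyran-4-yl]methyl}-4-methoxy-4-oxobutanoic acid F2. Esterification with tert-butyl 2,2,2-trichloroacetimidate then comes back to the route at 11.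

Step 5 is second. The amide base may remove the acidic diarylmethine proton at C1 (loss of configuration) or the ester enolate may attack the pyranone. The fallback avoids any strong base after the pyranone is in place by bringing C4 in with the enal. It sets out from 8, which is treated under the step 4 conditions with tert-butyl (2Z)-3-(dimethoxymethyl)-4-oxobut-2-enoate F3 in place of 9; F3 is made by amine-catalysed condensation of tert-butyl glyoxylate with 3,3-dimethoxypropanal. The product is 1-tert-butyl 4-methyl (2S)-2-{(S)-[3-(benzyloxy)-4-hydroxyphenyl][6-(tert-butoxycarbonyl)-2-oxo-2H-pyran-4-yl]methyl}-3-(dimethoxymethyl)butanedioate F4 (mixture at C3). Under the first acid stage of step 6 the acetal of F4 closes onto the arene with loss of methanol, and the route is rejoined at 13.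

Step 3 is third. The hydroxyalkylation may give ortho or para-to-benzyloxy isomers, or bis-arylation. The fallback fixes the regiochemistry with a boron group and sets out from 6. Bromination with N-bromosuccinimide para to the hydroxyl gives 2-(benzyloxy)-4-bromophenol F5. Borylation with Pd(dppf)Cl2, B2pin2 and KOAc gives 2-(benzyloxy)-4-(4,4,5,5-tetramethyl-1,3,2-dioxaborolan-2-yl)phenol F6. [Rh(cod)OH]2-catalysed 1,2-addition of F6 to aldehyde 5 gives carbinol 7, and TolSO2H in (CF3)2CHOH then returns the route at 8.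

**Further compounds**
F1 | step 4 | methyl (3R,4S)-4-[3-(benzyloxy)-4-hydroxyphenyl]-4-[6-(tert-butoxycarbonyl)-2-oxo-2H-pyran-4-yl]-3-formylbutanoate | Oc1ccc(cc1OCc1ccccc1)[C@@H](c1cc(C(=O)OC(C)(C)C)oc(=O)c1)[C@@H](CC(=O)OC)C=O
F2 | step 4 | (2R)-2-{(S)-[3-(benzyloxy)-4-hydroxyphenyl][6-(tert-butoxycarbonyl)-2-oxo-2H-pyran-4-yl]methyl}-4-methoxy-4-oxobutanoic acid | Oc1ccc(cc1OCc1ccccc1)[C@@H](c1cc(C(=O)OC(C)(C)C)oc(=O)c1)[C@@H](CC(=O)OC)C(=O)O
F3 | step 5 | tert-butyl (2Z)-3-(dimethoxymethyl)-4-oxobut-2-enoate | CC(C)(C)OC(=O)/C=C(\C(OC)OC)C=O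
F4 | step 5 | 1-tert-butyl 4-methyl (2S)-2-{(S)-[3-(benzyloxy)-4-hydroxyphenyl][6-(tert-butoxycarbonyl)-2-oxo-2H-pyran-4-yl]methyl}-3-(dimethoxymethyl)butanedioate (mixture at C3) | Oc1ccc(cc1OCc1ccccc1)[C@@H](c1cc(C(=O)OC(C)(C)C)oc(=O)c1)[C@@H](C(C(OC)OC)C(=O)OC)C(=O)OC(C)(C)C
F5 | step 3 | 2-(benzyloxy)-4-bromophenol | Oc1ccc(Br)cc1OCc1ccccc1
F6 | step 3 | 2-(benzyloxy)-4-(4,4,5,5-tetramethyl-1,3,2-dioxaborolan-2-yl)phenol | Oc1ccc(cc1OCc1ccccc1)B1OC(C)(C)C(C)(C)O1
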